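Slowness was plain in the grey run, where target was still climbing at its last reading, 66.8% at 10.0 h against 60.0% at 8.00 h, so I set that run beside the blue one to see where a flask stops.

| setting | blue | grey | flask |
|---|---|---|---|
| substrate | 1.4 M | 0.70 M | 1.4 M |
| coupling partner | 0.98 M | 0.98 M | 0.980 M |
| initiator | 210 mM | 210 mM | 210 mM |
| remark | the very flask that is asked about, followed so far | run made earlier |  |
| time |  |  | 8.0 d |

- blue (time / h: target / %): 12.0: 70.0; 30.0: 70.0; 72.0: 68.0; 144: 70.3
- grey (time / h: target / %): 2.50: 28.9; 5.00: 45.0; 8.00: 60.0; 10.0: 66.8

(each reading ± 1 percentage point)

- target that was removed still counts
- the numbers in the tables scatter by 1 percentage point (one standard deviation)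
- additions bring no volume worth counting

- zeta: at 8.0 d add coupling partner, 50.0% of the amount charged, then wait 4.0 d
- theta: change nothing and wait 4.0 d more
- epsilon: at 8.0 d add substrate, 50.0% of the amount charged, then wait 4.0 d
- beta: at 8.0 d take out 90% of the target then present, then wait 4.0 d

- target, in percent of the substrate first charged, at 8.0 d
- which option adds most target ("none" when 2 percentage points or less is all one gets) (zeta / theta / epsilon / beta / none)
- target present, with what was taken out counted in, in percent of the substrate first charged, after zeta
- target present, with what was taken out counted in, in percent of the substrate first charged, after beta

Read row by row, the blue column barely moved: 70.0% at 12.0 h and 70.3% at 144 h, with a mean reading of 69.6%. That flat line looked like a stop, not like slowness.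

So I divided the rate at which target appears by the rate at which coupling partner goes, and time dropped out. If each target takes one coupling partner and no other path takes any, that ratio is one, and target made equals partner spent. This gave me the partner ceiling, the charged coupling partner divided by the charged substrate, 70.0%, with the coupling partner as limiting reagent of the blue flask. The blue mean differs from it by 0.40 percentage points, less than the scatter of 1 point. In the grey run the same ratio is 1.40, so substrate caps that flask at 100%, and its last reading lay below that.

I therefore committed to 70.0% for the blue flask at 8.0 d. Theta, epsilon and beta leave the charged coupling partner and the first charge of substrate as they were, and removed target still counts, so the ceiling stays. Zeta lifts it to 100%, a room of 30 points, so I chose zeta, though the readings did not tell me how much of that room the flask would use.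

The forecast gave 70% at 8.0 d, 70.2% after zeta, 70% after beta, and as best option none, holding that “the initiator appears to die with time”. On the best option I differed.

    initiator → 2 initiating radical (k = 0.00130 min⁻¹)
    substrate + initiating radical → chain carrier (k = 1500 M⁻¹ min⁻¹)
    coupling partner + chain carrier → target + initiating radical (k = 4700 M⁻¹ min⁻¹)
    2 initiating radical → ended chains (k = 2.00 × 10⁶ M⁻¹ s⁻¹)
    coupling partner → decomposition product (k = 5.80 × 10⁻⁶ min⁻¹)

The blue flask gave 69.9% at 8.0 d, and zeta was best, reaching 81.8%, a gain of 12 points, while beta gave 69.9%. At 192 h the chain carrier held 11.9% of the substrate charged, beside 18.2% in free substrate. Against the partner ceiling of 70.0%, the blue target stood at 69.9%, and zeta stopped 18 points under 100%. In a neighbour flask, charged like blue but with 0.59 M of coupling partner, the ceiling of 42.1% met a target of 42.1%.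

The runs were computed for substances that don't exist; scatter was added.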